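**Retrosynthetic overview**
1. The target comes from late allylic C–H oxidation at C6 of its deoxo diester; the two esters come from a 1,3-diol, itself made by hydroxymethylation (C1) and hydroxyl-directed reduction (C11) of a tricyclic ketone.
2. The seven-membered ring (formed last) is closed by a 7-endo acyl-radical addition (C11 to C1) onto an ethylidenecyclobutane.
3. The cyclobutane and both six-membered rings are formed together by one intramolecular keteniminium–alkene [2+2] (bonds C2–C7 and C3–C8) of an acyclic (Z,E)-dienamide carrying a C2-symmetric pyrrolidine.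
4. Key step: Birch reduction of 3-methylanisole breaks the aromatic ring; ozonolysis then unzips it between C2 and C7, so the arene supplies C2–C7, the C4 methyl and the (Z)-C4=C5 olefin. This same six-carbon unit is re-closed in line 3 as the enone ring.
5. The remaining carbons come from isopropenylmagnesium bromide (C8, C9, CH3), trimethyl orthoacetate (C10, C11), an ethylidene ylide (C1, CH3), formaldehyde (CH2O), angelic acid and acetic anhydride.

**Atom labels** (order of the target SMILES): C1 = quaternary carbon with CH3 and CH2O; C2 = cyclobutane CH next to C1; C3 = bridgehead next to C4; C4 = methyl-bearing olefinic carbon; C5 = olefinic CH; C6 = ring carbonyl (CH2 until step 15); C7 = other bridgehead; C8 = quaternary cyclobutane carbon with CH3; C9, C10 = CH2; C11 = CH–OAc.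

**Assumption:** the sense of induction of the amide in step 6 is assigned by a test run; that of the (R,R)-ligand in step 11 is taken as drawn. Both are available in either hand, and the ligand's antipode is used if a test run shows the opposite sense.

**Convention:** 3-methylanisole (1) and angelic acid (17) are the numbered starting materials; small reagents that deliver atoms are given with SMILES under each step.

---

Step 1
Reactants: 1 3-methylanisole
Product: 2 1-methoxy-5-methylcyclohexa-1,4-diene
Conditions: Li, NH3 (l), t-BuOH, THF, −78 to −33 °C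
Reagents that add atoms: none
Why: Birch reduction breaks the aromaticity and leaves OMe and CH3 on the two isolated double bonds (2,5-dihydro product), so the ring fixes the cis relationship that becomes the (Z)-C4=C5 olefin; no stereocentre is formed.

Step 2
Reactants: 2 1-methoxy-5-methylcyclohexa-1,4-diene
Product: 3 methyl (3Z)-3-methyl-6-oxohex-3-enoate
Conditions: O3 (1 equiv), CH2Cl2/MeOH (4:1), pyridine (cat.), −78 °C; then Me2S
Reagents that add atoms: ozone, [O-][O+]=O
Why: Ozonolysis attacks the electron-rich enol-ether double bond much faster than the trialkyl olefin, so the ring opens between C2 (ester) and C7 (aldehyde) while the ring-derived olefin keeps its (Z) geometry.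

Step 3
Reactants: 3 methyl (3Z)-3-methyl-6-oxohex-3-enoate
Product: 4 methyl (3Z)-6-hydroxy-3,7-dimethylocta-3,7-dienoate (racemic carbinol)
Conditions: CH2=C(CH3)MgBr, THF, −78 °C; then H2O
Reagents that add atoms: isopropenylmagnesium bromide, CC(=C)[Mg]Br
Why: Grignard 1,2-addition is much faster at the aldehyde than at the ester at −78 °C; the carbinol centre is racemic and is destroyed in step 5.

Step 4
Reactants: 4 methyl (3Z)-6-hydroxy-3,7-dimethylocta-3,7-dienoate
Product: 5 (3Z)-1-(trans-2,5-dimethylpyrrolidin-1-yl)-6-hydroxy-3,7-dimethylocta-3,7-dien-1-one (both carbinol epimers)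
Conditions: trans-2,5-dimethylpyrrolidine (the enantiomer that gives (1S,5R,7R)-9), AlMe3, toluene, 0 to 60 °C; then H2O
Reagents that add atoms: trans-2,5-dimethylpyrrolidine, CC1CCC(C)N1
Why: Weinreb-type aminolysis of the ester by the Me2Al–NR2 reagent installs the C2-symmetric auxiliary and distinguishes this carboxyl from the ester made in step 5; no new stereocentre.

Step 5
Reactants: 5 (3Z)-1-(trans-2,5-dimethylpyrrolidin-1-yl)-6-hydroxy-3,7-dimethylocta-3,7-dien-1-one
Product: 6 methyl (4E,7Z)-10-(trans-2,5-dimethylpyrrolidin-1-yl)-4,8-dimethyl-10-oxodeca-4,7-dienoate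
Conditions: MeC(OMe)3, EtCO2H (cat.), xylene, 135 °C (MeOH distilled off)
Reagents that add atoms: trimethyl orthoacetate, CC(OC)(OC)OC
Why: Johnson–Claisen rearrangement through a chair transition state with the chain equatorial gives the (E)-C7=C8 olefin and adds C10 and C11; the carbinol stereocentre disappears.

Step 6
Reactants: 6 methyl (4E,7Z)-10-(trans-2,5-dimethylpyrrolidin-1-yl)-4,8-dimethyl-10-oxodeca-4,7-dienoate
Product: 9 methyl 3-[(1S,5R,7R)-2,7-dimethyl-6-oxobicyclo[3.1.1]hept-2-en-7-yl]propanoate, via keteniminium triflate 7 (not isolated), via cyclobutaniminium triflate 8 (not isolated)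
Conditions: Tf2O, 2,6-di-tert-butyl-4-methylpyridine, ClCH2CH2Cl (0.01 M), 0 to 80 °C; then aq. NaHCO3
Reagents that add atoms: water (ketone oxygen), O; trifluoromethanesulfonic anhydride (triflate counter-ion of 7 and 8 only), O=S(=O)(OS(=O)(=O)C(F)(F)F)C(F)(F)F
Why: Proposed new method: amide activation gives the vinylogous keteniminium ion 7, whose electrophilic central carbon C2 is attacked by the less substituted olefin carbon C7, and the tertiary cation at C8 then closes onto C3 (crossed [2+2]; closest known reactions are Snider's vinylketene route to chrysanthenone and Ghosez's auxiliary-controlled intramolecular keteniminium–alkene cycloadditions); the (Z)-C4=C5 olefin holds the partners cis, the (E)-C7=C8 geometry puts the C8 methyl syn to the ene bridge and the chain anti, and the C2-symmetric pyrrolidine selects the olefin face, fixing C3, C7 and C8.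

Step 7
Reactants: 9 methyl 3-[(1S,5R,7R)-2,7-dimethyl-6-oxobicyclo[3.1.1]hept-2-en-7-yl]propanoate
Product: 10 methyl 3-[(1S,5R,7R)-6-ethylidene-2,7-dimethylbicyclo[3.1.1]hept-2-en-7-yl]propanoate (E/Z mixture)
Conditions: EtPPh3Br, KOtBu, THF, 0 °C; then 9, 0 to 60 °C
Reagents that add atoms: ethyltriphenylphosphonium bromide, CC[P+](c1ccccc1)(c1ccccc1)c1ccccc1.[Br-]
Why: Wittig olefination of the strained cyclobutanone, which cannot enolise because both α-carbons are bridgeheads, with a non-stabilised ylide that leaves the ester alone; the ethylidene geometry is irrelevant.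

Step 8
Reactants: 10 methyl 3-[(1S,5R,7R)-6-ethylidene-2,7-dimethylbicyclo[3.1.1]hept-2-en-7-yl]propanoate
Product: 11 Se-methyl 3-[(1S,5R,7R)-6-ethylidene-2,7-dimethylbicyclo[3.1.1]hept-2-en-7-yl]propaneselenoate
Conditions: Me2AlSeMe (pre-formed from AlMe3 and Se), CH2Cl2, 0 to 25 °C; then H2O
Reagents that add atoms: dimethylaluminium methaneselenolate, C[Se][Al](C)C
Why: Direct ester-to-selenoester exchange (Kozikowski) gives the acyl-radical precursor without touching any stereocentre.

Step 9
Reactants: 11 Se-methyl 3-[(1S,5R,7R)-6-ethylidene-2,7-dimethylbicyclo[3.1.1]hept-2-en-7-yl]propaneselenoate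
Product: 13 (1S,2S,7R,8S)-3,7,11-trimethyltricyclo[5.4.0.0(2,8)]undec-10-en-4-one (both C-3 epimers), via acyl radical 12 (not isolated)
Conditions: Bu3SnH (syringe pump), AIBN, benzene (0.005 M), 80 °C
Reagents that add atoms: none
Why: Boger-type acyl-radical cyclisation: the acyl radical on the axial C9–C10 chain adds 7-endo to the less substituted ethylidene carbon C1 (6-exo attack would hit the fully substituted C2), and the cyclobutyl radical at C2 takes H from Bu3SnH at its only free position, so C2–H is fixed by the ring; the C1 epimer mixture is erased in step 10.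

Step 10
Reactants: 13 (1S,2S,7R,8S)-3,7,11-trimethyltricyclo[5.4.0.0(2,8)]undec-10-en-4-one
Product: 14 trimethyl{[(1S,2S,7R,8S)-3,7,11-trimethyltricyclo[5.4.0.0(2,8)]undeca-3,10-dien-4-yl]oxy}silane
Conditions: Me3SiCl, NaI, Et3N, MeCN, 25 °C
Reagents that add atoms: chlorotrimethylsilane, C[Si](C)(C)Cl
Why: Thermodynamic silyl enol ether formation (Me3SiI made in situ) favours the more substituted C1=C11 enol ether and removes the C1 stereocentre.

Step 11
Reactants: 14 trimethyl{[(1S,2S,7R,8S)-3,7,11-trimethyltricyclo[5.4.0.0(2,8)]undeca-3,10-dien-4-yl]oxy}silane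
Product: 15 (1S,2S,3S,7R,8S)-3-(hydroxymethyl)-3,7,11-trimethyltricyclo[5.4.0.0(2,8)]undec-10-en-4-one
Conditions: Sc(OSO2CF3)3 (10 mol %), (R,R)-6,6'-bis(1-hydroxy-2,2-dimethylpropyl)-2,2'-bipyridine (12 mol %), aq. HCHO, DME/H2O (9:1), −20 °C
Reagents that add atoms: formaldehyde, C=O
Why: Kobayashi catalytic asymmetric hydroxymethylation (aqueous Mukaiyama aldol): the two flanks of the core are almost mirror images and give no facial bias at C1, so the chiral catalyst decides and delivers CH2OH to the face on the C3 side, creating quaternary C1; any enantiomeric core carried from step 6 becomes a separable diastereomer here.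

Step 12
Reactants: 15 (1S,2S,3S,7R,8S)-3-(hydroxymethyl)-3,7,11-trimethyltricyclo[5.4.0.0(2,8)]undec-10-en-4-one
Product: 16 (1S,2S,3S,4R,7R,8S)-3-(hydroxymethyl)-3,7,11-trimethyltricyclo[5.4.0.0(2,8)]undec-10-en-4-ol
Conditions: Me4N[BH(OAc)3], MeCN/AcOH (1:1), −30 °C
Reagents that add atoms: none
Why: Evans–Saksena hydroxyl-directed reduction: the CH2OH group binds boron and delivers hydride to C11 from its own face, so the new C11–OH is trans to CH2OH and cis to the C1 methyl.

Step 13
Reactants: 16 (1S,2S,3S,4R,7R,8S)-3-(hydroxymethyl)-3,7,11-trimethyltricyclo[5.4.0.0(2,8)]undec-10-en-4-ol; 17 angelic acid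
Product: 18 [(1S,2S,3S,4R,7R,8S)-4-hydroxy-3,7,11-trimethyltricyclo[5.4.0.0(2,8)]undec-10-en-3-yl]methyl (2Z)-2-methylbut-2-enoate
Conditions: 17, 2,4,6-Cl3C6H2COCl, Et3N, toluene, 25 °C; then 16, 80 °C (no DMAP)
Reagents that add atoms: none
Why: Yamaguchi-type mixed-anhydride esterification without a nucleophilic catalyst avoids angelate-to-tiglate isomerisation, and the primary alcohol reacts much faster than the hindered secondary one.

Step 14
Reactants: 18 [(1S,2S,3S,4R,7R,8S)-4-hydroxy-3,7,11-trimethyltricyclo[5.4.0.0(2,8)]undec-10-en-3-yl]methyl (2Z)-2-methylbut-2-enoate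
Product: 19 [(1S,2S,3S,4R,7R,8S)-4-(acetyloxy)-3,7,11-trimethyltricyclo[5.4.0.0(2,8)]undec-10-en-3-yl]methyl (2Z)-2-methylbut-2-enoate
Conditions: Ac2O, pyridine, DMAP (cat.), CH2Cl2, 25 °C
Reagents that add atoms: acetic anhydride, CC(=O)OC(C)=O
Why: DMAP-catalysed acetylation of the remaining secondary alcohol; no stereocentre changes.

Step 15
Reactants: 19 [(1S,2S,3S,4R,7R,8S)-4-(acetyloxy)-3,7,11-trimethyltricyclo[5.4.0.0(2,8)]undec-10-en-3-yl]methyl (2Z)-2-methylbut-2-enoate
Product: 20 [(1S,2R,3S,4R,7S,8S)-4-(acetyloxy)-3,7,11-trimethyl-9-oxotricyclo[5.4.0.0(2,8)]undec-10-en-3-yl]methyl (2Z)-2-methylbut-2-enoate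
Conditions: CrO3, 3,5-dimethylpyrazole, CH2Cl2, −20 °C
Reagents that add atoms: chromium trioxide, O=[Cr](=O)=O
Why: Allylic C–H oxidation with the CrO3–3,5-dimethylpyrazole complex (as in α-pinene to verbenone) converts the only allylic ring CH2 (C6) into the conjugated ketone; the electron-poor angelate olefin and bridgehead C–H bonds are not attacked, and the CIP letters at C-2 and C-7 change only because the new carbonyl changes priorities.

---

**Compound list**

1 | 3-methylanisole | COc1cccc(C)c1 | starting material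
2 | 1-methoxy-5-methylcyclohexa-1,4-diene | COC1=CCC=C(C)C1 | intermediate
3 | methyl (3Z)-3-methyl-6-oxohex-3-enoate | COC(=O)C/C(C)=C\CC=O | intermediate
4 | methyl (3Z)-6-hydroxy-3,7-dimethylocta-3,7-dienoate (racemic) | COC(=O)C/C(C)=C\CC(O)C(C)=C | intermediate
5 | (3Z)-1-(trans-2,5-dimethylpyrrolidin-1-yl)-6-hydroxy-3,7-dimethylocta-3,7-dien-1-one (carbinol epimers; the structures do not show the pyrrolidine's hand) | CC1CCC(C)N1C(=O)C/C(C)=C\CC(O)C(C)=C | intermediate
6 | methyl (4E,7Z)-10-(trans-2,5-dimethylpyrrolidin-1-yl)-4,8-dimethyl-10-oxodeca-4,7-dienoate | CC1CCC(C)N1C(=O)C/C(C)=C\C/C=C(\C)CCC(=O)OC | intermediate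
7 | keteniminium triflate of 6 (N+=C2=C3 cumulene) | CC1CCC(C)[N+]1=C=C/C(C)=C\C/C=C(\C)CCC(=O)OC.[O-]S(=O)(=O)C(F)(F)F | intermediate
8 | cyclobutaniminium triflate (the [2+2] adduct, C2=N+) | CC1CCC(C)[N+]1=C1[C@H]2C(C)=CC[C@@H]1[C@@]2(C)CCC(=O)OC.[O-]S(=O)(=O)C(F)(F)F | intermediate
9 | methyl 3-[(1S,5R,7R)-2,7-dimethyl-6-oxobicyclo[3.1.1]hept-2-en-7-yl]propanoate (7-CH3 syn to the C2=C3 bridge) | O=C1[C@H]2C(C)=CC[C@@H]1[C@@]2(C)CCC(=O)OC | intermediate
10 | methyl 3-[(1S,5R,7R)-6-ethylidene-2,7-dimethylbicyclo[3.1.1]hept-2-en-7-yl]propanoate (E/Z mixture) | CC=C1[C@H]2C(C)=CC[C@@H]1[C@@]2(C)CCC(=O)OC | intermediate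
11 | Se-methyl 3-[(1S,5R,7R)-6-ethylidene-2,7-dimethylbicyclo[3.1.1]hept-2-en-7-yl]propaneselenoate | CC=C1[C@H]2C(C)=CC[C@@H]1[C@@]2(C)CCC(=O)[Se]C | intermediate
12 | acyl radical derived from 11 | CC=C1[C@H]2C(C)=CC[C@@H]1[C@@]2(C)CC[C]=O | intermediate
13 | (1S,2S,7R,8S)-3,7,11-trimethyltricyclo[5.4.0.0(2,8)]undec-10-en-4-one (C-3 epimers) | CC1[C@@H]2[C@H]3C(C)=CC[C@@H]2[C@@]3(C)CCC1=O | intermediate
14 | trimethyl{[(1S,2S,7R,8S)-3,7,11-trimethyltricyclo[5.4.0.0(2,8)]undeca-3,10-dien-4-yl]oxy}silane | CC=1[C@@H]2[C@H]3C(C)=CC[C@@H]2[C@@]3(C)CCC=1O[Si](C)(C)C | intermediate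
15 | (1S,2S,3S,7R,8S)-3-(hydroxymethyl)-3,7,11-trimethyltricyclo[5.4.0.0(2,8)]undec-10-en-4-one | OC[C@]1(C)[C@@H]2[C@H]3C(C)=CC[C@@H]2[C@@]3(C)CCC1=O | intermediate
16 | (1S,2S,3S,4R,7R,8S)-3-(hydroxymethyl)-3,7,11-trimethyltricyclo[5.4.0.0(2,8)]undec-10-en-4-ol | OC[C@]1(C)[C@@H]2[C@H]3C(C)=CC[C@@H]2[C@@]3(C)CC[C@H]1O | intermediate
17 | angelic acid, (2Z)-2-methylbut-2-enoic acid | C/C=C(/C)C(=O)O | starting material
18 | [(1S,2S,3S,4R,7R,8S)-4-hydroxy-3,7,11-trimethyltricyclo[5.4.0.0(2,8)]undec-10-en-3-yl]methyl (2Z)-2-methylbut-2-enoate | C/C=C(/C)C(=O)OC[C@]1(C)[C@@H]2[C@H]3C(C)=CC[C@@H]2[C@@]3(C)CC[C@H]1O | intermediate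
19 | [(1S,2S,3S,4R,7R,8S)-4-(acetyloxy)-3,7,11-trimethyltricyclo[5.4.0.0(2,8)]undec-10-en-3-yl]methyl (2Z)-2-methylbut-2-enoate | C/C=C(/C)C(=O)OC[C@]1(C)[C@@H]2[C@H]3C(C)=CC[C@@H]2[C@@]3(C)CC[C@H]1OC(C)=O | intermediate
20 | [(1S,2R,3S,4R,7S,8S)-4-(acetyloxy)-3,7,11-trimethyl-9-oxotricyclo[5.4.0.0(2,8)]undec-10-en-3-yl]methyl (2Z)-2-methylbut-2-enoate | C/C=C(/C)C(=O)OC[C@]1(C)[C@@H]2[C@H]3C(C)=CC(=O)[C@@H]2[C@@]3(C)CC[C@H]1OC(C)=O | target

---

**Total step count:** 15. **Longest linear sequence:** 15 steps (1 to 20); angelic acid 17 enters at step 13.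

**Three steps most likely to fail**

Step 6 (keteniminium [2+2]). The conjugated keteniminium ion may decompose or cyclise poorly, and the level of auxiliary control is untested on this substrate. The fallback runs the cycloaddition with the neutral vinylketene (Snider-type) and resolves afterwards; it sets out from 4 and comes back at 9. Ti(OiPr)4-catalysed transesterification of 4 with allyl alcohol gives prop-2-en-1-yl (3Z)-6-hydroxy-3,7-dimethylocta-3,7-dienoate F1. Johnson–Claisen rearrangement as in step 5 gives the allyl methyl diester F2. Pd(PPh3)4 and morpholine remove the allyl group to give (3Z,6E)-10-methoxy-3,7-dimethyl-10-oxodeca-3,6-dienoic acid F3. Oxalyl chloride, then Et3N in refluxing toluene at high dilution, generates the vinylketene, which closes to the racemic ketone, that is 9 together with its (1R,5S,7S)-enantiomer F4. Preparative HPLC on a chiral stationary phase delivers 9.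

Step 9 (7-endo acyl-radical closure). Simple reduction of the selenoester or poor addition to the hindered ethylidene could dominate. The fallback closes the ring by an ionic Dieckmann condensation instead; it sets out from 9, bypasses steps 7 and 8, and comes back at 13. Reformatsky addition of methyl 2-bromopropanoate (Zn, THF) to 9 gives the tertiary cyclobutanol F5. Dehydration with SOCl2 and pyridine, which can only go towards the side chain because both ring α-carbons are bridgeheads, gives the alkylidene diester F6. Mg in MeOH reduces the enoate, hydrogen reaching C2 from the face not blocked by the C9 chain, to give the saturated diester F7. KOtBu in THF effects the Dieckmann condensation (C10 enolate onto the propanoate ester, the only mode that leaves an acidic β-keto ester) to give the β-keto ester F8. LiCl in wet DMSO at 150 °C (Krapcho) then gives 13.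

Step 11 (catalyst-controlled hydroxymethylation). The hindered tetrasubstituted enol ether may hydrolyse faster than it reacts, or the catalyst may give poor face selection. The fallback replaces catalyst control by stoichiometric enolate alkylation and separation of epimers; it sets out from 14 and comes back at 15. MeLi converts 14 into the lithium enolate, which is alkylated at C1 with 4-methoxybenzyl chloromethyl ether to give the (3S)-ether F9 and its (3R)-epimer F10. These are separated by chromatography, and DDQ in wet CH2Cl2 removes the 4-methoxybenzyl group from F9 to give 15.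

**Further compounds**

F1 | step 6 | prop-2-en-1-yl (3Z)-6-hydroxy-3,7-dimethylocta-3,7-dienoate | C=CCOC(=O)C/C(C)=C\CC(O)C(C)=C
F2 | step 6 | 10-methyl 1-prop-2-en-1-yl (3Z,6E)-3,7-dimethyldeca-3,6-dienedioate | C=CCOC(=O)C/C(C)=C\C/C=C(\C)CCC(=O)OC
F3 | step 6 | (3Z,6E)-10-methoxy-3,7-dimethyl-10-oxodeca-3,6-dienoic acid | OC(=O)C/C(C)=C\C/C=C(\C)CCC(=O)OC
F4 | step 6 | methyl 3-[(1R,5S,7S)-2,7-dimethyl-6-oxobicyclo[3.1.1]hept-2-en-7-yl]propanoate (enantiomer of 9) | O=C1[C@@H]2C(C)=CC[C@H]1[C@]2(C)CCC(=O)OC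
F5 | step 9 | methyl 2-[6-hydroxy-7-(3-methoxy-3-oxopropyl)-2,7-dimethylbicyclo[3.1.1]hept-2-en-6-yl]propanoate (ring centres as in 9; carbinol and side-chain epimers) | COC(=O)C(C)C1(O)[C@H]2C(C)=CC[C@@H]1[C@@]2(C)CCC(=O)OC
F6 | step 9 | methyl 2-[7-(3-methoxy-3-oxopropyl)-2,7-dimethylbicyclo[3.1.1]hept-2-en-6-ylidene]propanoate (ring centres as in 9; E/Z mixture) | COC(=O)C(C)=C1[C@H]2C(C)=CC[C@@H]1[C@@]2(C)CCC(=O)OC
F7 | step 9 | methyl 2-[7-(3-methoxy-3-oxopropyl)-2,7-dimethylbicyclo[3.1.1]hept-2-en-6-yl]propanoate (ring centres as in 9; C6–H syn to the ene bridge; side-chain epimers) | COC(=O)C(C)[C@@H]1[C@H]2C(C)=CC[C@@H]1[C@@]2(C)CCC(=O)OC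
F8 | step 9 | methyl 3,7,11-trimethyl-4-oxotricyclo[5.4.0.0(2,8)]undec-10-ene-5-carboxylate (ring centres as in 13; C-3 and C-5 epimers) | CC1[C@@H]2[C@H]3C(C)=CC[C@@H]2[C@@]3(C)CC(C(=O)OC)C1=O
F9 | step 11 | (3S)-3-{[(4-methoxyphenyl)methoxy]methyl}-3,7,11-trimethyltricyclo[5.4.0.0(2,8)]undec-10-en-4-one (other centres as in 15) | COc1ccc(COC[C@]2(C)[C@@H]3[C@H]4C(C)=CC[C@@H]3[C@@]4(C)CCC2=O)cc1
F10 | step 11 | (3R)-3-{[(4-methoxyphenyl)methoxy]methyl}-3,7,11-trimethyltricyclo[5.4.0.0(2,8)]undec-10-en-4-one (C-3 epimer of F9) | COc1ccc(COC[C@@]2(C)[C@@H]3[C@H]4C(C)=CC[C@@H]3[C@@]4(C)CCC2=O)cc1
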